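Ring C is closed last. The route exploits the fact that C13 is the β-carbon of the ring D enone (C15 ketone, C16=C13) and is tethered to C9 through C11 and C12. A C12 radical, made from a primary iodide, attacks C13 in a 6-exo conjugate addition that forges C12–C13, the bicyclo[3.2.1]octane and the C13 stereocentre in one operation. Its precursor is a δ-lactone spiro-linked at C8 to a cyclopentenone and at C10 to ring A, carrying on C9 a CH(OTBS)CH2I side chain. It is assembled from a ring A epoxide and an (S)-butenolide by a titanium-mediated radical coupling, followed by spiro-annulation and lactone transposition.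

Key step: step 19

Remark: atom numbers are ent-kaurane numbers and α/β refer to the customary drawing (C20 and the C19 methyl α; H5, H9 and the C15–C16 bridge β); epoxide 11 is used as both spiro epimers, since they give the same C10 radical; O6 and O18 are carried as triisopropylsilyl (TIPS) ethers so that they survive the acidic and fluoride steps, and only O11 is a TBS ether.

Step 1
Reactants: 1 1,4-dioxaspiro[4.5]dec-6-en-8-one
Product: 2 7-(hydroxymethyl)-1,4-dioxaspiro[4.5]dec-6-en-8-one
Conditions: 37% aq. CH2O, DMAP (0.2 equiv), THF–H2O, rt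
Reagents that add atoms: formaldehyde, C=O
Why: Morita–Baylis–Hillman hydroxymethylation, in which the amine adds to the enone β-carbon, the enolate captures formaldehyde and elimination restores the enone, so that C18 sits on the future C4; no stereocentre is formed.

Step 2
Reactants: 2 7-(hydroxymethyl)-1,4-dioxaspiro[4.5]dec-6-en-8-one
Product: 3 TIPS ether of 2
Conditions: iPr3SiCl, imidazole, DMF, rt
Reagents that add atoms: chlorotri(propan-2-yl)silane, CC(C)[Si](Cl)(C(C)C)C(C)C
Why: Routine silylation of a primary alcohol; the TIPS group is chosen because it must later survive butyllithium, acetic acid, mild aqueous acid and one equivalent of fluoride.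

Step 3
Reactants: 3 TIPS ether of 2
Product: 4 (8R)-allylic alcohol
Conditions: (S)-2-methyl-CBS-oxazaborolidine (0.2 equiv), BH3·SMe2, THF, −30 °C; MeOH
Reagents that add atoms: none
Why: Corey–Bakshi–Shibata reduction, in which the α-branched alkenyl flank acts as the large group, so that the (S)-catalyst should deliver hydride to the face that gives the 8R carbinol, the only reagent-controlled stereocentre of ring A.

Step 4
Reactants: 4 (8R)-allylic alcohol
Product: 5 (tributylstannyl)methyl ether of 4
Conditions: KH, THF, 0 °C; Bu3SnCH2I, rt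
Reagents that add atoms: tributyl(iodomethyl)stannane, CCCC[Sn](CCCC)(CCCC)CI
Why: Williamson etherification of the potassium alkoxide with a primary iodide; the carbinol centre is not touched.

Step 5
Reactants: 5 (tributylstannyl)methyl ether of 4
Product: 6 (6S)-homoallylic alcohol
Conditions: n-BuLi, THF, −78 to −40 °C; aq. NH4Cl
Reagents that add atoms: none
Why: Wittig–Still [2,3]-sigmatropic rearrangement after tin–lithium exchange, which is suprafacial and so places the CH2OH group (C6) on C5 on the ring face formerly occupied by the C–O bond while moving the alkene to C3=C4.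

Step 6
Reactants: 6 (6S)-homoallylic alcohol
Product: 7 cyclopropane alcohol
Conditions: Et2Zn, CH2I2, CH2Cl2, 0 °C to rt
Reagents that add atoms: diiodomethane, ICI
Why: Hydroxyl-directed Simmons–Smith cyclopropanation, in which the zinc alkoxide of the homoallylic C6 hydroxyl delivers the methylene to the alkene face cis to the CH2OH group, so that the new carbon on C4 (future C19) is cis to C6.

Step 7
Reactants: 7 cyclopropane alcohol
Product: 8 bis-TIPS cyclopropane
Conditions: iPr3SiCl, imidazole, DMF, rt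
Reagents that add atoms: chlorotri(propan-2-yl)silane, CC(C)[Si](Cl)(C(C)C)C(C)C
Why: Routine silylation of the primary alcohol, which also removes the free hydroxyl before the acidic hydrogenolysis.

Step 8
Reactants: 8 bis-TIPS cyclopropane
Product: 9 bis-TIPS methyl ketal
Conditions: H2 (3 atm), PtO2, AcOH–EtOAc, rt
Reagents that add atoms: none
Why: Catalytic hydrogenolysis of a cyclopropane at its least substituted bond (CH2–CH), the established way to turn a cyclopropane methylene into an angular methyl group, which leaves the C4 configuration untouched and so gives the C19 methyl cis to C6 and trans to C18.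

Step 9
Reactants: 9 bis-TIPS methyl ketal
Product: 10 (2S,3S)-cyclohexanone
Conditions: PPTS, acetone–H2O, 40 °C
Reagents that add atoms: water, O
Why: Acid-catalysed ketal hydrolysis under conditions mild enough to spare the TIPS ethers and to keep enolisation towards the hindered C5 methine slow.

Step 10
Reactants: 10 (2S,3S)-cyclohexanone
Product: 11 spiro-epoxide
Conditions: Me3S I, KN(SiMe3)2, THF, −10 °C to rt
Reagents that add atoms: trimethylsulfonium iodide, C[S+](C)C.[I-]
Why: Corey–Chaykovsky epoxidation, in which the ylide should add to the carbonyl faster than it deprotonates the hindered C5–H; the configuration of the new spiro carbon is irrelevant because it becomes a radical in step 12.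

Step 11
Reactants: 12 (5S)-5-(hydroxymethyl)furan-2(5H)-one
Product: 13 butenolide tosylate
Conditions: TsCl, pyridine, CH2Cl2, 0 °C
Reagents that add atoms: 4-methylbenzenesulfonyl chloride, Cc1ccc(cc1)S(Cl)(=O)=O
Why: Routine sulfonylation of a primary alcohol, which installs the leaving group needed in step 17 without touching the stereocentre (future C11).

Step 12
Reactants: 11 spiro-epoxide; 13 butenolide tosylate
Product: 14 hydroxy γ-lactone
Conditions: Cp2TiCl2 (0.3 equiv), Zn dust, 2,4,6-collidine·HCl, THF, rt; 11 added slowly to 13 (2 equiv)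
Reagents that add atoms: none
Why: Titanocene-mediated reductive epoxide opening (Cp2TiCl, trivalent titanium) followed by Giese addition: the tertiary C10 radical adds to the butenolide β-carbon anti to the CH2OTs group (C9 trans to C12) and is attacked from the equatorial direction of the ring A chair, away from the axial C19 methyl and trans to the C5 side chain (C20 α, C9 β), after which the α-lactone radical is reduced and protonated.

Step 13
Reactants: 14 hydroxy γ-lactone
Product: 15 triethylsilyl ether of 14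
Conditions: Et3SiCl, imidazole, CH2Cl2, 0 °C
Reagents that add atoms: chlorotriethylsilane, CC[Si](Cl)(CC)CC
Why: Routine silylation that masks the C20 hydroxyl so that no alkoxide can attack the lactone or the tosylate during the enolate steps, with a group that fluoride removes before the TIPS ethers.

Step 14
Reactants: 15 triethylsilyl ether of 14
Product: 16 C8-acetyl γ-lactone
Conditions: LiN(SiMe3)2 (2.2 equiv), THF, −78 °C; 1-acetylimidazole, −78 to −20 °C; aq. NH4Cl
Reagents that add atoms: 1-acetylimidazole, CC(=O)n1ccnc1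
Why: Claisen-type C-acylation of the lactone enolate, driven by deprotonation of the β-keto lactone by the second equivalent of base; C8 stays epimerisable and is fixed in step 15.

Step 15
Reactants: 16 C8-acetyl γ-lactone
Product: 17 C8-acetyl C8-allyl γ-lactone
Conditions: K2CO3, allyl bromide, acetone, rt
Reagents that add atoms: 3-bromoprop-1-ene, C=CCBr
Why: Alkylation of a β-keto lactone enolate, in which allyl bromide approaches the planar five-membered enolate anti to the bulky quaternary C10 substituent on the adjacent C9, so that C14 is trans and the acetyl carbon C15 cis to C10, the C8 configuration of the target.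

Step 16
Reactants: 17 C8-acetyl C8-allyl γ-lactone
Product: 19 spiro-cyclopentenone γ-lactone, via keto aldehyde 18 (not isolated)
Conditions: O3, CH2Cl2, −78 °C; PPh3; then Bn2NH·CF3CO2H (0.3 equiv), PhH, 50 °C
Reagents that add atoms: ozone, [O-][O+]=O
Why: Ozonolysis of the allyl group gives the C13 aldehyde, and an amine-salt-catalysed intramolecular aldol condensation of the methyl ketone carbon C16 onto C13, the only ring closure open to this 1,4-dicarbonyl unit, forms and dehydrates ring D to the C16=C13 enone.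

Step 17
Reactants: 19 spiro-cyclopentenone γ-lactone
Product: 21 epoxy δ-lactone, via C20 alcohol 20 (not isolated)
Conditions: Bu4NF (1.1 equiv), THF, −20 to 0 °C
Reagents that add atoms: none
Why: Fluoride cleaves the triethylsilyl ether, the C20 alkoxide undergoes intramolecular transesterification at C7 through a six-membered transition state, and the released C11 alkoxide closes the epoxide by Williamson displacement of the tosylate, which makes the lactone transposition irreversible and leaves C11 unchanged because its C–O bond is never broken.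

Step 18
Reactants: 21 epoxy δ-lactone
Product: 23 iodide, via iodohydrin 22 (not isolated)
Conditions: LiI, AcOH, THF, 0 °C; then TBSOTf, 2,6-lutidine, CH2Cl2, −78 °C
Reagents that add atoms: lithium iodide, [Li+].[I-]; tert-butyldimethylsilyl trifluoromethanesulfonate, CC(C)(C)[Si](C)(C)OS(=O)(=O)C(F)(F)F
Why: SN2 opening of the terminal epoxide by iodide at the primary carbon C12 under buffered protic conditions, followed at once by silylation of the C11 hydroxyl so that it cannot re-close the epoxide or migrate the acyl group back.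

Step 19
Reactants: 23 iodide
Product: 24 bicyclo[3.2.1]octan-15-one
Conditions: (Me3Si)3SiH (1.5 equiv, syringe pump), AIBN (0.2 equiv), PhH (0.005 M), 80 °C
Reagents that add atoms: none
Why: The silyl radical removes iodine from 23, the nucleophilic primary C12 radical adds to C13, the electron-poor β-carbon of the spiro enone, and the α-keto radical at C16 takes hydrogen from the silane to carry the chain; the closest known reaction type is the Giese-type 6-exo cyclisation of alkyl iodides onto cycloalkenones to give bridged bicyclic ketones. The new ring (C12, C11, C9, C8, C14, C13) closes in the 6-exo-trig mode and, together with ring D, makes the bicyclo[3.2.1]octanone. The only new stereocentre, C13, is set by the tether: the C11–C12 chain on C9 spans only the enone face syn to C9, so the C8 and C9 configurations fixed in steps 12 and 15 dictate H13 α. Attack at C16 would also close a six-membered ring (through C15), but it is polarity-mismatched and would leave an unstabilised secondary radical at C13, so regioselectivity rests on the polarisation of the enone. The step needs ring closure to outrun hydrogen transfer to the C12 radical, which high dilution and slow addition of the silane secure; the β-silyloxy group is not expelled from a carbon radical.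

Step 20
Reactants: 24 bicyclo[3.2.1]octan-15-one
Product: 27 16-methylene ketone, via Mannich base 25 (not isolated), via ammonium iodide 26 (not isolated)
Conditions: LiN(SiMe3)2, THF, −78 °C; Me2N=CH2 I, −78 to 0 °C; then MeI, CH2Cl2, rt; then aq. NaHCO3
Reagents that add atoms: N,N-dimethylmethyleneiminium iodide (Eschenmoser's salt), C=[N+](C)C.[I-]
Why: Eschenmoser methylenation: C16 is the only enolisable position because C8 is quaternary, so the Mannich reaction of the lithium enolate, N-methylation and base-induced elimination of trimethylamine give the exo-methylene ketone without touching any stereocentre.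

Step 21
Reactants: 27 16-methylene ketone
Product: 28 CNP0152458.1
Conditions: HF·pyridine, pyridine, THF, 0 °C to rt
Reagents that add atoms: none
Why: Fluoride-mediated cleavage of the two primary TIPS ethers and the secondary TBS ether under buffered, non-basic conditions that the α-methylene ketone and the δ-lactone should tolerate.

Compound list
1 | 1,4-dioxaspiro[4.5]dec-6-en-8-one | O=C1CCC2(OCCO2)C=C1 | starting material
2 | 7-(hydroxymethyl)-1,4-dioxaspiro[4.5]dec-6-en-8-one | O=C1CCC2(OCCO2)C=C1CO | intermediate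
3 | 7-({[tri(propan-2-yl)silyl]oxy}methyl)-1,4-dioxaspiro[4.5]dec-6-en-8-one | O=C1CCC2(OCCO2)C=C1CO[Si](C(C)C)(C(C)C)C(C)C | intermediate
4 | (8R)-7-({[tri(propan-2-yl)silyl]oxy}methyl)-1,4-dioxaspiro[4.5]dec-6-en-8-ol | O[C@@H]1CCC2(OCCO2)C=C1CO[Si](C(C)C)(C(C)C)C(C)C | intermediate
5 | tributyl({[(8R)-7-({[tri(propan-2-yl)silyl]oxy}methyl)-1,4-dioxaspiro[4.5]dec-6-en-8-yl]oxy}methyl)stannane | CCCC[Sn](CCCC)(CCCC)CO[C@@H]1CCC2(OCCO2)C=C1CO[Si](C(C)C)(C(C)C)C(C)C | intermediate
6 | [(6S)-7-({[tri(propan-2-yl)silyl]oxy}methyl)-1,4-dioxaspiro[4.5]dec-7-en-6-yl]methanol | OC[C@@H]1C(CO[Si](C(C)C)(C(C)C)C(C)C)=CCCC12OCCO2 | intermediate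
7 | [1-({[tri(propan-2-yl)silyl]oxy}methyl)spiro[bicyclo[4.1.0]heptane-3,2'-[1,3]dioxolan]-2-yl]methanol, cyclopropane CH2 cis to the CH2OH group | OC[C@@H]1[C@]2(CO[Si](C(C)C)(C(C)C)C(C)C)C[C@@H]2CCC13OCCO3 | intermediate
8 | TIPS ether of 7 (both CH2O groups silylated, cyclopropane CH2 cis to the C2 side chain) | CC(C)[Si](C(C)C)(C(C)C)OC[C@@H]1[C@]2(CO[Si](C(C)C)(C(C)C)C(C)C)C[C@@H]2CCC13OCCO3 | intermediate
9 | (6S,7S)-7-methyl-6,7-bis({[tri(propan-2-yl)silyl]oxy}methyl)-1,4-dioxaspiro[4.5]decane | CC(C)[Si](C(C)C)(C(C)C)OC[C@@H]1[C@@](C)(CO[Si](C(C)C)(C(C)C)C(C)C)CCCC12OCCO2 | intermediate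
10 | (2S,3S)-3-methyl-2,3-bis({[tri(propan-2-yl)silyl]oxy}methyl)cyclohexan-1-one (C10 ketone; C6 cis to the C19 methyl) | CC(C)[Si](C(C)C)(C(C)C)OC[C@@H]1[C@@](C)(CO[Si](C(C)C)(C(C)C)C(C)C)CCCC1=O | intermediate
11 | (4S,5S)-5-methyl-4,5-bis({[tri(propan-2-yl)silyl]oxy}methyl)-1-oxaspiro[2.5]octane, both epimers at C3 | CC(C)[Si](C(C)C)(C(C)C)OC[C@@H]1[C@@](C)(CO[Si](C(C)C)(C(C)C)C(C)C)CCCC12CO2 | intermediate
12 | (5S)-5-(hydroxymethyl)furan-2(5H)-one | OC[C@@H]1C=CC(=O)O1 | starting material
13 | [(2S)-5-oxo-2,5-dihydrofuran-2-yl]methyl 4-methylbenzenesulfonate | Cc1ccc(cc1)S(=O)(=O)OC[C@@H]1C=CC(=O)O1 | intermediate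
14 | hydroxy γ-lactone: oxolan-2-one (C7 carbonyl, O on C11) bearing CH2OTs (C12) on C11 and, trans to it on C9, the quaternary C10 of ring A; C10 carries CH2OH (C20, α); 4α-methyl, 4β- and 5α-CH2OTIPS, 9β-H | O=C1C[C@@H]([C@@H](COS(=O)(=O)c2ccc(C)cc2)O1)[C@]2(CO)CCC[C@](C)(CO[Si](C(C)C)(C(C)C)C(C)C)[C@H]2CO[Si](C(C)C)(C(C)C)C(C)C | intermediate
15 | C20 triethylsilyl ether of 14 | O=C1C[C@@H]([C@@H](COS(=O)(=O)c2ccc(C)cc2)O1)[C@]2(CO[Si](CC)(CC)CC)CCC[C@](C)(CO[Si](C(C)C)(C(C)C)C(C)C)[C@H]2CO[Si](C(C)C)(C(C)C)C(C)C | intermediate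
16 | C8-acetyl derivative of 15 (β-keto lactone, C8 epimers and enol) | O=C1C(C(C)=O)[C@@H]([C@@H](COS(=O)(=O)c2ccc(C)cc2)O1)[C@]2(CO[Si](CC)(CC)CC)CCC[C@](C)(CO[Si](C(C)C)(C(C)C)C(C)C)[C@H]2CO[Si](C(C)C)(C(C)C)C(C)C | intermediate
17 | C8-acetyl C8-allyl γ-lactone; allyl (C14, C13) trans and acetyl (C15, C16) cis to C10 on the lactone ring | O=C1[C@@](C(C)=O)(CC=C)[C@@H]([C@@H](COS(=O)(=O)c2ccc(C)cc2)O1)[C@]2(CO[Si](CC)(CC)CC)CCC[C@](C)(CO[Si](C(C)C)(C(C)C)C(C)C)[C@H]2CO[Si](C(C)C)(C(C)C)C(C)C | intermediate
18 | keto aldehyde from 17 (C13 aldehyde in place of the vinyl group) | O=C1[C@@](C(C)=O)(CC=O)[C@@H]([C@@H](COS(=O)(=O)c2ccc(C)cc2)O1)[C@]2(CO[Si](CC)(CC)CC)CCC[C@](C)(CO[Si](C(C)C)(C(C)C)C(C)C)[C@H]2CO[Si](C(C)C)(C(C)C)C(C)C | intermediate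
19 | spiro-cyclopentenone γ-lactone: ring D enone (C15 ketone, C16=C13) spiro at C8 to the 7,11-lactone; C20 OSiEt3; C12 OTs | O=C1C=CC[C@]12[C@H]([C@]3(CO[Si](CC)(CC)CC)CCC[C@](C)(CO[Si](C(C)C)(C(C)C)C(C)C)[C@H]3CO[Si](C(C)C)(C(C)C)C(C)C)[C@@H](COS(=O)(=O)c4ccc(C)cc4)OC2=O | intermediate
20 | C20 alcohol from 19 (formed as its alkoxide) | O=C1C=CC[C@]12[C@H]([C@]3(CO)CCC[C@](C)(CO[Si](C(C)C)(C(C)C)C(C)C)[C@H]3CO[Si](C(C)C)(C(C)C)C(C)C)[C@@H](COS(=O)(=O)c4ccc(C)cc4)OC2=O | intermediate
21 | epoxy δ-lactone: 7,20-lactone spiro at C8 to the cyclopentenone and at C10 to ring A; C9 carries the (11S)-oxiranyl group | O=C1C=CC[C@]12[C@@H]([C@H]3CO3)[C@@]1(CCC[C@](C)(CO[Si](C(C)C)(C(C)C)C(C)C)[C@H]1CO[Si](C(C)C)(C(C)C)C(C)C)COC2=O | intermediate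
22 | iodohydrin from 21 (11α-OH, C12 iodide) | O=C1C=CC[C@]12[C@@H]([C@@H](CI)O)[C@@]1(CCC[C@](C)(CO[Si](C(C)C)(C(C)C)C(C)C)[C@H]1CO[Si](C(C)C)(C(C)C)C(C)C)COC2=O | intermediate
23 | key-step precursor: spiro cyclopentenone 7,20-lactone with 11α-OTBS, C12 iodide, O6 and O18 as TIPS ethers | O=C1C=CC[C@]12[C@@H]([C@@H](CI)O[Si](C)(C)C(C)(C)C)[C@@]1(CCC[C@](C)(CO[Si](C(C)C)(C(C)C)C(C)C)[C@H]1CO[Si](C(C)C)(C(C)C)C(C)C)COC2=O | intermediate
24 | key-step product: 6,7-seco-ent-kauran-15-one 7,20-lactone with unsubstituted C16 methylene, 11α-OTBS, O6 and O18 as TIPS ethers, 13α-H | C1C(=O)[C@]23C[C@H]1C[C@@H](O[Si](C)(C)C(C)(C)C)[C@H]2[C@@]1(CCC[C@](C)(CO[Si](C(C)C)(C(C)C)C(C)C)[C@H]1CO[Si](C(C)C)(C(C)C)C(C)C)COC3=O | intermediate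
25 | 16-(dimethylaminomethyl) ketone (Mannich base, C16 epimers) | CN(C)CC1C(=O)[C@]23C[C@H]1C[C@@H](O[Si](C)(C)C(C)(C)C)[C@H]2[C@@]1(CCC[C@](C)(CO[Si](C(C)C)(C(C)C)C(C)C)[C@H]1CO[Si](C(C)C)(C(C)C)C(C)C)COC3=O | intermediate
26 | trimethylammonium iodide of 25 | C[N+](C)(C)CC1C(=O)[C@]23C[C@H]1C[C@@H](O[Si](C)(C)C(C)(C)C)[C@H]2[C@@]1(CCC[C@](C)(CO[Si](C(C)C)(C(C)C)C(C)C)[C@H]1CO[Si](C(C)C)(C(C)C)C(C)C)COC3=O.[I-] | intermediate
27 | 16-methylene ketone: tris-silyl ether of the target (11-OTBS, 6- and 18-OTIPS) | C=C1C(=O)[C@]23C[C@H]1C[C@@H](O[Si](C)(C)C(C)(C)C)[C@H]2[C@@]1(CCC[C@](C)(CO[Si](C(C)C)(C(C)C)C(C)C)[C@H]1CO[Si](C(C)C)(C(C)C)C(C)C)COC3=O | intermediate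
28 | CNP0152458.1: 6,11α,18-trihydroxy-15-oxo-6,7-seco-ent-kaur-16-en-7,20-olide | C=C1C(=O)[C@]23C[C@H]1C[C@@H](O)[C@H]2[C@@]1(CCC[C@](C)(CO)[C@H]1CO)COC3=O | target

Total steps: 21. Longest linear sequence: 20 steps (steps 1–10 and 12–21 from compound 1); the butenolide branch is one step (step 11).

Steps most likely to fail

Step 19. Hydrogen transfer to the C12 radical may outrun ring closure, or the side chain may be held away from C13, so that only deiodination occurs. The hydrogen donor would then be removed altogether. Iodide 23 is submitted to a nickel-catalysed reductive conjugate addition (NiCl2(dme), 2,2':6',2''-terpyridine, Mn powder, Et3SiCl, DMF, rt). The alkyl fragment is delivered to C13 and the enolate is trapped on oxygen, giving the triethylsilyl enol ether F1. Brief treatment with dilute HCl in THF at 0 °C should hydrolyse the enol ether and bring the route back to ketone 24.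

Step 12. The hindered tertiary C10 radical may be reduced further or eliminated (to the exocyclic alkene or allylic alcohol) faster than it adds to the β-substituted lactone. The radical would then be generated oxidatively. Ketone 10 is methylenated (Ph3P=CH2, THF) to the exocyclic alkene F2, dihydroxylated (OsO4 cat., N-methylmorpholine N-oxide) to the diol F3, and silylated at the primary hydroxyl (Et3SiCl, imidazole) to the tertiary alcohol F4. Oxalyl chloride followed by water converts F4 into the hydrogen oxalate F5. Irradiation of F5 with 13, CsF and Ir[dF(CF3)ppy]2(dtbbpy)PF6 under blue light in DME–DMF should expel two molecules of CO2 and deliver the same C10 radical to the butenolide with the same facial preferences. This gives 15 directly, where the route is rejoined.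

Step 17. The C20 alkoxide may attack the C15 ketone (retro-Claisen opening of ring D) or displace the C12 sulfonate (tetrahydropyran formation) instead of transferring the acyl group. The lactone would then be transposed before C8 is made quaternary. Hydroxy lactone 14 with NaH in THF should give the epoxy δ-lactone F6 without a competing ketone. LiCl/AcOH followed by TBSOTf/2,6-lutidine gives the chloro silyl ether F7. LiN(iPr)2 and allyl bromide give the C8-allyl lactone F8. A second enolisation and addition of acetaldehyde, anti to the C9 side chain on the six-membered lactone, gives the aldol F9 with C15 trans to C11. Dess–Martin oxidation gives the methyl ketone F10. Ozonolysis and amine-salt aldol condensation as in step 16 give the chloro enone F11. Finkelstein exchange (NaI, butanone, reflux) returns to 23.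

Further compounds
F1 | step 19 | triethylsilyl enol ether of ketone 24 (C15–O–SiEt3, C15=C16) | C1=C(O[Si](CC)(CC)CC)[C@]23C[C@H]1C[C@@H](O[Si](C)(C)C(C)(C)C)[C@H]2[C@@]1(CCC[C@](C)(CO[Si](C(C)C)(C(C)C)C(C)C)[C@H]1CO[Si](C(C)C)(C(C)C)C(C)C)COC3=O
F2 | step 12 | exocyclic alkene from ketone 10 (C10=C20 methylidene) | CC(C)[Si](C(C)C)(C(C)C)OC[C@@H]1[C@@](C)(CO[Si](C(C)C)(C(C)C)C(C)C)CCCC1=C
F3 | step 12 | C10,C20 diol from F2 (C10 epimers) | CC(C)[Si](C(C)C)(C(C)C)OC[C@@H]1[C@@](C)(CO[Si](C(C)C)(C(C)C)C(C)C)CCCC1(O)CO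
F4 | step 12 | C20 triethylsilyl ether of F3 (tertiary C10 alcohol) | CC(C)[Si](C(C)C)(C(C)C)OC[C@@H]1[C@@](C)(CO[Si](C(C)C)(C(C)C)C(C)C)CCCC1(O)CO[Si](CC)(CC)CC
F5 | step 12 | hydrogen oxalate of F4 | CC(C)[Si](C(C)C)(C(C)C)OC[C@@H]1[C@@](C)(CO[Si](C(C)C)(C(C)C)C(C)C)CCCC1(OC(=O)C(=O)O)CO[Si](CC)(CC)CC
F6 | step 17 | epoxy δ-lactone with C8 methylene (7,20-lactone, 11,12-epoxide) | O=C1C[C@@H]([C@H]2CO2)[C@@]3(CCC[C@](C)(CO[Si](C(C)C)(C(C)C)C(C)C)[C@H]3CO[Si](C(C)C)(C(C)C)C(C)C)CO1
F7 | step 17 | 11α-OTBS C12 chloride δ-lactone | O=C1C[C@@H]([C@@H](CCl)O[Si](C)(C)C(C)(C)C)[C@@]3(CCC[C@](C)(CO[Si](C(C)C)(C(C)C)C(C)C)[C@H]3CO[Si](C(C)C)(C(C)C)C(C)C)CO1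
F8 | step 17 | C8-allyl derivative of F7 (C8 epimers) | O=C1C(CC=C)[C@@H]([C@@H](CCl)O[Si](C)(C)C(C)(C)C)[C@@]3(CCC[C@](C)(CO[Si](C(C)C)(C(C)C)C(C)C)[C@H]3CO[Si](C(C)C)(C(C)C)C(C)C)CO1
F9 | step 17 | C8-allyl C8-(1-hydroxyethyl) δ-lactone (C15 carbinol epimers, C15 trans to C11) | O=C1[C@](CC=C)(C(C)O)[C@@H]([C@@H](CCl)O[Si](C)(C)C(C)(C)C)[C@@]3(CCC[C@](C)(CO[Si](C(C)C)(C(C)C)C(C)C)[C@H]3CO[Si](C(C)C)(C(C)C)C(C)C)CO1
F10 | step 17 | C8-allyl C8-acetyl δ-lactone | O=C1[C@](CC=C)(C(C)=O)[C@@H]([C@@H](CCl)O[Si](C)(C)C(C)(C)C)[C@@]3(CCC[C@](C)(CO[Si](C(C)C)(C(C)C)C(C)C)[C@H]3CO[Si](C(C)C)(C(C)C)C(C)C)CO1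
F11 | step 17 | C12 chloride analogue of 23 | O=C1C=CC[C@]12[C@@H]([C@@H](CCl)O[Si](C)(C)C(C)(C)C)[C@@]1(CCC[C@](C)(CO[Si](C(C)C)(C(C)C)C(C)C)[C@H]1CO[Si](C(C)C)(C(C)C)C(C)C)COC2=O
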